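## The problem

The target **10**, 5-hydroxy-3,7-dimethoxy-2-[4-(3-methylbut-2-enyloxy)phenyl]-4H-chromen-4-one, is a flavonol ether. Ring A (benzene) is fused to the 4-pyranone ring C, and ring B is attached to C2 by a single C–C bond. There is no stereocentre, and the prenyl alkene carries two identical methyl groups, so the task is one of regiochemistry and oxygen differentiation only. Four oxygens are in four different states: OMe on C3 of ring C, OMe on C7, free OH on C5, and a prenyl ether on C4' of ring B. Because C3 bears oxygen, ring C must be closed in a way that leaves a handle on C3. The prenyl ether is the fragile group: its alkene adds halonium electrophiles, its allylic C–O bond is cut by Lewis and Brønsted acids, and strong heating invites Claisen rearrangement, so it must enter after all such reagents. The pyranone is open to attack by hard nucleophiles at C2, which limits strongly basic conditions late in the route. The enabling feature is ring A: the carbonyl-bearing carbon C4a lies between two oxygen-bearing carbons, C5 and C8a. In a 2,4,6-trimethoxyphenyl alkynyl ketone these two ortho-methoxy oxygens are equivalent, so either can become O1 by attacking the alkyne carbon that becomes C2, while the triggering electrophile lands on the carbon next to the carbonyl, which is C3. The C4 carbonyl later distinguishes the 5-oxygen from the 7-oxygen by chelation.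

## Retrosynthesis

**10 ⇒ 8 + 9.** The O–CH2 bond of the prenyl ether is cut first, giving the diphenol 5-hydroxy-2-(4-hydroxyphenyl)-3,7-dimethoxy-4H-chromen-4-one **8** and prenyl bromide **9**. Carrying the prenyl group from the start would rule out an electrophilic ring closure and a Lewis-acid deprotection, so it is attached last. The forward reaction must alkylate the 4'-OH and leave the 5-OH alone. The 5-OH is hydrogen-bonded to the C4 carbonyl and is far less acidic and less nucleophilic, so this is expected.

**8 ⇒ 7.** The 5-O–CH3 bond and the 4'-O–benzyl bond are restored, giving 2-(4-benzyloxyphenyl)-3,5,7-trimethoxy-4H-chromen-4-one **7**. Ring A returns to a uniform dimethoxy pattern, and ring B carries a group distinct from methyl that survives coupling, iodination and copper chemistry. One Lewis acid should remove both groups. The forward step must leave the 7-OMe and the 3-OMe intact; the six-membered chelate between the 5-oxygen and the carbonyl is what makes the 5-position unique.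

**7 ⇒ 6.** The C3–OMe bond is cut to the vinylic iodide 2-(4-benzyloxyphenyl)-3-iodo-5,7-dimethoxy-4H-chromen-4-one **6**. Oxidising C3 of an unsubstituted flavone would need a strong-base metalation or a dioxirane; here the halogen is a free by-product of ring closure. The forward reaction is a copper-catalysed C–O coupling with methanol on a hindered sp2 iodide, and it must avoid conjugate attack of methoxide at C2.

**6 ⇒ 4 (via 5).** The O1–C2 bond is cut, opening ring C to the ynone 3-(4-benzyloxyphenyl)-1-(2,4,6-trimethoxyphenyl)prop-2-yn-1-one **4**. This cut is preferred over the C2–C3 or C3–C4 cuts because it alone makes use of the symmetry of ring A and places the C3 handle in the same operation. The precursor is acyclic and assembled from two simple pieces. The forward reaction is an iodine monochloride-induced 6-endo-dig closure through the methyloxonium ion **5**. It must be selective for the alkyne over the electron-rich ring A.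

**4 ⇒ 2 + 3; 2 ⇒ 1.** The bond between the carbonyl carbon and the alkyne is cut, giving 2,4,6-trimethoxybenzoyl chloride **2** and 1-benzyloxy-4-ethynylbenzene **3**. The chloride **2** comes from 2,4,6-trimethoxybenzoic acid **1**. The alternative cut at the aryl–carbonyl bond would need a Friedel–Crafts acylation with an alkynoyl chloride, which is less clean. The forward acyl Sonogashira coupling must tolerate two ortho substituents on the acid chloride.

## Roads not taken

**Alternative 1:** enolate acylation of a salicylate acetonide, then cyclodehydration.
- **Cut:** C3–C4 and O1–C2, so ring C is built from a ring-A salicylate and a ring-B α-methoxy ketone.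
- **Forward key step:** the lithium enolate of 2-methoxy-1-[4-(methoxymethoxy)phenyl]ethanone **A2** attacks the carbonyl of 7-methoxy-5-(methoxymethoxy)-2,2-dimethyl-4H-1,3-benzodioxin-4-one **A1**. The acetonide fragment is expelled and the 2-hydroxyaryl 1,3-diketone **A3** forms. HCl in methanol then closes O1–C2 with loss of water and of both methoxymethyl groups, giving 5-hydroxy-2-(4-hydroxyphenyl)-3,7-dimethoxy-4H-chromen-4-one **A4**.
- **Merits:** the C3 oxygen arrives already methylated and at the right oxidation level. **A4** is the same compound as **8**, so this road would meet the chosen one at its last step without iodine, copper or boron reagents. Its deprotection is milder and carries no risk of 3-O-demethylation; in this respect it is the better road.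
- **Weak points:** neither **A1** nor **A2** is a catalogue compound (about three and two operations). Making **A1** means telling apart three phenolic oxygens of a phloroglucinol-type acid, the problem that symmetry removes in the chosen plan. The carbonyl of **A1** is flanked by an ortho alkoxy group and deactivated by two donors. The enolate of **A2** is hindered and must be used at least twofold, because **A3** is more acidic than **A2**. O-acylation can compete.
- **Comparison:** about seven operations to **A4** against five to **8**. The chosen plan sets a short, symmetric, convergent opening against the gentler closing of this road.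

**Alternative 2:** SNAr closure of ring C at the aryl–oxygen bond.
- **Cut:** O1–C8a.
- **Forward key step:** the enolate of 1-(2,6-difluoro-4-methoxyphenyl)-2-methoxy-3-[4-(3-methylbut-2-enyloxy)phenyl]propane-1,3-dione **A5** (K2CO3, DMF, heat) displaces one ortho fluoride through the oxygen of the ring-B carbonyl. The product is 5-fluoro-3,7-dimethoxy-2-[4-(3-methylbut-2-enyloxy)phenyl]-4H-chromen-4-one **A6**. Exchange of the remaining fluorine for hydroxyl would give **10**.
- **Merits:** the prenyl ether and the 3-OMe are carried from the start under base only, no protecting group is needed, and the two fluorines are equivalent. In protecting-group economy this road beats the chosen plan.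
- **Weak points:** the displacement is activated by one ortho carbonyl only, and the para methoxy group weakens that pull. **A5** is a 2-alkoxy-1,3-diketone, awkward to make and liable to retro-Claisen cleavage in hot carbonate. The decisive problem is the end: an oxygen nucleophile strong enough to displace the C5 fluoride of **A6** also adds to C2 and opens the pyranone, and a masked hydroxide would have to be unmasked without acid because of the prenyl ether.
- **Comparison:** similar in length, but the least secure transformation falls on the last and most valuable intermediate. The chosen plan ends with a phenol alkylation.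

**Alternative 3:** intramolecular ester Wittig closure at C2=C3.
- **Cut:** the C2=C3 double bond.
- **Forward key step:** heating 3-(tert-butyldimethylsilyloxy)-5-methoxy-2-[2-methoxy-2-(triphenylphosphoranylidene)acetyl]phenyl 4-(3-methylbut-2-enyloxy)benzoate **A7** in toluene lets the ylide carbon attack the neighbouring aryl ester carbonyl. The phosphine oxide is expelled, giving 5-(tert-butyldimethylsilyloxy)-3,7-dimethoxy-2-[4-(3-methylbut-2-enyloxy)phenyl]-4H-chromen-4-one **A8**. Fluoride desilylation would give **10**.
- **Merits:** a neutral closure, every oxygen but one in its final form, and the mildest end game of the four roads.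
- **Weak points:** **A7** needs ring A with three differently substituted oxygens (silyl, methyl, aroyl), so the symmetry is spent on protecting-group work. The α-methoxy acyl ylide is not reached by the usual α-halo ketone and phosphine sequence without an extra oxygenation step. The ylide carbon, bearing both methoxy and acyl groups, is hindered and weakly nucleophilic toward an ester. Long heating would be needed, under which silyl or aroyl migration between the ortho oxygens becomes possible.
- **Comparison:** better in end-game mildness, worse in length (eight or more operations expected) and in how surely its precursor can be made. The chosen plan pays with ICl and BCl3 but uses both before the prenyl group exists.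

Key step: step 3

Assumption: 1-benzyloxy-4-ethynylbenzene **3** is taken as a catalogue compound.

## Route

Step 1
Reactants: 1 2,4,6-trimethoxybenzoic acid
Product: 2 2,4,6-trimethoxybenzoyl chloride
Conditions: (COCl)2, DMF (cat.), CH2Cl2, 0 °C → rt; evaporate, use crude
Reagents that add atoms: oxalyl chloride, ClC(=O)C(=O)Cl
Why: Acid chloride formation through the chloroiminium species from DMF and oxalyl chloride; anhydrous, non-aqueous conditions avoid the acid-promoted protodecarboxylation to which this electron-rich acid is prone, and the by-products are gases.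

Step 2
Reactants: 2 2,4,6-trimethoxybenzoyl chloride; 3 1-benzyloxy-4-ethynylbenzene
Product: 4 3-(4-benzyloxyphenyl)-1-(2,4,6-trimethoxyphenyl)prop-2-yn-1-one
Conditions: PdCl2(PPh3)2 (2 mol%), CuI (4 mol%), Et3N, THF, rt, degassed
Reagents that add atoms: none
Why: Acyl Sonogashira coupling: the acyl chloride adds oxidatively to zerovalent palladium formed from PdCl2(PPh3)2, the copper acetylide from 3, CuI and Et3N transmetalates, and reductive elimination gives the ynone; the two ortho methoxy groups slow but should not block oxidative addition, and aryl methyl and benzyl ethers are inert.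

Step 3
Reactants: 4 3-(4-benzyloxyphenyl)-1-(2,4,6-trimethoxyphenyl)prop-2-yn-1-one
Product: 6 2-(4-benzyloxyphenyl)-3-iodo-5,7-dimethoxy-4H-chromen-4-one, via O-methyloxonium chloride 5 (not isolated)
Conditions: ICl (1.1 equiv), CH2Cl2, −78 °C; aq. Na2S2O3 quench at −78 °C
Reagents that add atoms: iodine monochloride, ClI
Why: This is the iodocyclisation of an ortho-methoxyaryl alkynyl ketone, a known route to 3-iodochromones and 3-iodoflavones. ICl delivers I+ to the alkyne carbon next to the carbonyl, because the positive charge then develops on the other alkyne carbon, where the 4-benzyloxyphenyl group stabilises it. One ortho-methoxy oxygen attacks that benzylic carbon anti to iodine in a 6-endo-dig closure, forming O1–C2 and ring C as the methyloxonium ion 5. Chloride then removes the O-methyl group by SN2 displacement, giving chloromethane and the neutral pyranone 6 with iodine fixed on C3. A 5-exo-dig closure would require oxygen to attack the carbonyl-bearing alkyne carbon, the electron-rich end of the activated alkyne, so it is not expected. The two ortho-methoxy groups are related by the symmetry of ring A, so both closures give the same product, and no stereocentre is formed. The selectivity the step really needs is alkyne over arene: the two free positions of ring A lie between methoxy groups and can be iodinated, and this is countered by the donor-activated alkyne reacting first at −78 °C, a near-stoichiometric charge of ICl and a cold reductive quench. Benzyl and methyl ethers are inert to ICl at this temperature, and no phenol or alkene is present.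

Step 4
Reactants: 6 2-(4-benzyloxyphenyl)-3-iodo-5,7-dimethoxy-4H-chromen-4-one
Product: 7 2-(4-benzyloxyphenyl)-3,5,7-trimethoxy-4H-chromen-4-one
Conditions: CuI (10 mol%), 3,4,7,8-tetramethyl-1,10-phenanthroline (20 mol%), Cs2CO3, MeOH–toluene, 90 °C, sealed
Reagents that add atoms: methanol, CO
Why: Ullmann-type copper-catalysed C–O coupling of an sp2 carbon–iodine bond with an aliphatic alcohol, established for aryl and vinylic iodides with phenanthroline ligands; carbonate in methanol feeds the copper methoxide while keeping free methoxide low, which protects C2 of the pyranone from conjugate attack, and the donor aryl group on C2 lowers its electrophilicity further.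

Step 5
Reactants: 7 2-(4-benzyloxyphenyl)-3,5,7-trimethoxy-4H-chromen-4-one
Product: 8 5-hydroxy-2-(4-hydroxyphenyl)-3,7-dimethoxy-4H-chromen-4-one
Conditions: BCl3 (4 equiv), C6HMe5 (3 equiv), CH2Cl2, −78 → 0 °C; then H2O
Reagents that add atoms: none
Why: Lewis-acid ether cleavage: BCl3 removes the aryl benzyl ether at low temperature, the benzyl cation being trapped by pentamethylbenzene in a Friedel–Crafts reaction, and on warming it removes the 5-O-methyl group through a six-membered dichloroboron chelate with the C4 carbonyl. The 7-OMe has no such assistance, and the 3-OMe is spared because the carbonyl is then tied up in the 5-O chelate and a second chelate would be five-membered.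

Step 6
Reactants: 8 5-hydroxy-2-(4-hydroxyphenyl)-3,7-dimethoxy-4H-chromen-4-one; 9 prenyl bromide (1-bromo-3-methylbut-2-ene)
Product: 10 5-hydroxy-3,7-dimethoxy-2-[4-(3-methylbut-2-enyloxy)phenyl]-4H-chromen-4-one
Conditions: 9 (1.1 equiv), K2CO3, acetone, 50 °C
Reagents that add atoms: none
Why: Williamson ether synthesis: the 4'-OH, vinylogously conjugated to the C4 carbonyl, is the more acidic and the unhindered phenol, whereas the 5-OH is locked in a hydrogen bond to that carbonyl and is not alkylated by one equivalent of halide under carbonate; SN2 attack at the primary allylic carbon gives the O-prenyl ether.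

## Compound list

1 | 2,4,6-trimethoxybenzoic acid | COc1cc(OC)c(C(=O)O)c(OC)c1 | starting material
2 | 2,4,6-trimethoxybenzoyl chloride | COc1cc(OC)c(C(=O)Cl)c(OC)c1 | intermediate
3 | 1-benzyloxy-4-ethynylbenzene | C#Cc1ccc(OCc2ccccc2)cc1 | starting material
4 | 3-(4-benzyloxyphenyl)-1-(2,4,6-trimethoxyphenyl)prop-2-yn-1-one | COc1cc(OC)c(C(=O)C#Cc2ccc(OCc3ccccc3)cc2)c(OC)c1 | intermediate
5 | 2-(4-benzyloxyphenyl)-3-iodo-5,7-dimethoxy-1-methyl-4-oxo-4H-chromen-1-ium chloride | COc1cc(OC)c2C(=O)C(I)=C(c3ccc(OCc4ccccc4)cc3)[O+](C)c2c1.[Cl-] | intermediate
6 | 2-(4-benzyloxyphenyl)-3-iodo-5,7-dimethoxy-4H-chromen-4-one | COc1cc(OC)c2c(=O)c(I)c(-c3ccc(OCc4ccccc4)cc3)oc2c1 | intermediate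
7 | 2-(4-benzyloxyphenyl)-3,5,7-trimethoxy-4H-chromen-4-one | COc1cc(OC)c2c(=O)c(OC)c(-c3ccc(OCc4ccccc4)cc3)oc2c1 | intermediate
8 | 5-hydroxy-2-(4-hydroxyphenyl)-3,7-dimethoxy-4H-chromen-4-one | COc1cc(O)c2c(=O)c(OC)c(-c3ccc(O)cc3)oc2c1 | intermediate
9 | prenyl bromide (1-bromo-3-methylbut-2-ene) | CC(C)=CCBr | starting material
10 | 5-hydroxy-3,7-dimethoxy-2-[4-(3-methylbut-2-enyloxy)phenyl]-4H-chromen-4-one | COc1cc(O)c2c(=O)c(OC)c(-c3ccc(OCC=C(C)C)cc3)oc2c1 | target

## Step count and risks

Total steps: 6. Longest linear sequence: 6 steps (1 → 2 → 4 → 6 → 7 → 8 → 10); 3 and 9 are bought.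

**Step 3 (key step).** The most likely failure is electrophilic iodination of ring A, before or after closure. Its two free positions each sit between two methoxy groups and are only weakly deactivated by the twisted carbonyl. Addition of ICl across the alkyne without closure is a second possibility. The fallback closes the ring without an external electrophile and introduces iodine afterwards through a carbanion, so ring A cannot compete. It sets out from alkyne 3. Excess lithium acetylide of 3 (n-BuLi, THF, −78 °C) is added to the lithium phenoxide of commercial 2-hydroxy-4,6-dimethoxybenzaldehyde F1, giving racemic 2-[3-(4-benzyloxyphenyl)-1-hydroxyprop-2-ynyl]-3,5-dimethoxyphenol F2. MnO2 in CH2Cl2 oxidises the propargylic alcohol to 3-(4-benzyloxyphenyl)-1-(2-hydroxy-4,6-dimethoxyphenyl)prop-2-yn-1-one F3. Diethylamine in ethanol adds to the ynone and the phenol displaces the amine (addition–elimination, a formal 6-endo oxa-Michael closure), giving 2-(4-benzyloxyphenyl)-5,7-dimethoxy-4H-chromen-4-one F4. Deprotonation at C3 with LiN(iPr)2 in THF at −78 °C and quenching with I2 returns to 6.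

**Step 4.** Conjugate attack of methoxide at C2 with opening of the pyranone, or reductive loss of iodine, may outrun C–O coupling at the hindered C3 position. The fallback reverses the polarity of C3 and sets out from 6. Iodine–magnesium exchange with iPrMgCl·LiCl (THF, −40 °C) gives [2-(4-benzyloxyphenyl)-5,7-dimethoxy-4-oxo-4H-chromen-3-yl]magnesium chloride F5. B(OMe)3 converts it into dimethyl [2-(4-benzyloxyphenyl)-5,7-dimethoxy-4-oxo-4H-chromen-3-yl]boronate F6. NaBO3·4H2O in aqueous THF oxidises the C–B bond in the same flask to 2-(4-benzyloxyphenyl)-3-hydroxy-5,7-dimethoxy-4H-chromen-4-one F7. O-Methylation of F7 (MeI, K2CO3, acetone) returns to 7.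

**Step 5.** Over-cleavage at the 3-O-methyl group, which is also next to the carbonyl, or Friedel–Crafts benzylation of ring A by the benzyl cation may occur. The fallback separates the two cleavages and sets out from 7. Hydrogenolysis (H2, Pd/C, EtOAc–MeOH) removes the benzyl group without any cation and gives 2-(4-hydroxyphenyl)-3,5,7-trimethoxy-4H-chromen-4-one F8. AlBr3 in MeCN at 0 °C then cleaves only the chelated 5-O-methyl group and returns to 8.

**Step 2.** Oxidative addition of the doubly ortho-substituted, electron-rich acid chloride may be slow, so that copper-mediated alkyne homocoupling or hydrolysis of 2 takes over. The fallback replaces the cross-coupling by carbonyl addition and oxidation and sets out from 3. The lithium acetylide of 3 (n-BuLi, THF, −78 °C) is added to commercial 2,4,6-trimethoxybenzaldehyde F9, giving racemic 3-(4-benzyloxyphenyl)-1-(2,4,6-trimethoxyphenyl)prop-2-yn-1-ol F10. MnO2 in CH2Cl2 oxidises F10 and returns to 4.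

## Further compounds

F1 | step 3 | 2-hydroxy-4,6-dimethoxybenzaldehyde | COc1cc(O)c(C=O)c(OC)c1
F2 | step 3 | 2-[3-(4-benzyloxyphenyl)-1-hydroxyprop-2-ynyl]-3,5-dimethoxyphenol (racemic) | COc1cc(O)c(C(O)C#Cc2ccc(OCc3ccccc3)cc2)c(OC)c1
F3 | step 3 | 3-(4-benzyloxyphenyl)-1-(2-hydroxy-4,6-dimethoxyphenyl)prop-2-yn-1-one | COc1cc(O)c(C(=O)C#Cc2ccc(OCc3ccccc3)cc2)c(OC)c1
F4 | step 3 | 2-(4-benzyloxyphenyl)-5,7-dimethoxy-4H-chromen-4-one | COc1cc(OC)c2c(=O)cc(-c3ccc(OCc4ccccc4)cc3)oc2c1
F5 | step 4 | [2-(4-benzyloxyphenyl)-5,7-dimethoxy-4-oxo-4H-chromen-3-yl]magnesium chloride | COc1cc(OC)c2c(=O)c([Mg]Cl)c(-c3ccc(OCc4ccccc4)cc3)oc2c1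
F6 | step 4 | dimethyl [2-(4-benzyloxyphenyl)-5,7-dimethoxy-4-oxo-4H-chromen-3-yl]boronate | COB(OC)c1c(-c2ccc(OCc3ccccc3)cc2)oc2cc(OC)cc(OC)c2c1=O
F7 | step 4 | 2-(4-benzyloxyphenyl)-3-hydroxy-5,7-dimethoxy-4H-chromen-4-one | COc1cc(OC)c2c(=O)c(O)c(-c3ccc(OCc4ccccc4)cc3)oc2c1
F8 | step 5 | 2-(4-hydroxyphenyl)-3,5,7-trimethoxy-4H-chromen-4-one | COc1cc(OC)c2c(=O)c(OC)c(-c3ccc(O)cc3)oc2c1
F9 | step 2 | 2,4,6-trimethoxybenzaldehyde | COc1cc(OC)c(C=O)c(OC)c1
F10 | step 2 | 3-(4-benzyloxyphenyl)-1-(2,4,6-trimethoxyphenyl)prop-2-yn-1-ol (racemic) | COc1cc(OC)c(C(O)C#Cc2ccc(OCc3ccccc3)cc2)c(OC)c1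
A1 | alternative 1 | 7-methoxy-5-(methoxymethoxy)-2,2-dimethyl-4H-1,3-benzodioxin-4-one | COCOc1cc(OC)cc2OC(C)(C)OC(=O)c12
A2 | alternative 1 | 2-methoxy-1-[4-(methoxymethoxy)phenyl]ethanone | COCC(=O)c1ccc(OCOC)cc1
A3 | alternative 1 | 1-[2-hydroxy-4-methoxy-6-(methoxymethoxy)phenyl]-2-methoxy-3-[4-(methoxymethoxy)phenyl]propane-1,3-dione | COCOc1cc(OC)cc(O)c1C(=O)C(OC)C(=O)c1ccc(OCOC)cc1
A4 | alternative 1 | 5-hydroxy-2-(4-hydroxyphenyl)-3,7-dimethoxy-4H-chromen-4-one | COc1cc(O)c2c(=O)c(OC)c(-c3ccc(O)cc3)oc2c1
A5 | alternative 2 | 1-(2,6-difluoro-4-methoxyphenyl)-2-methoxy-3-[4-(3-methylbut-2-enyloxy)phenyl]propane-1,3-dione | COc1cc(F)c(C(=O)C(OC)C(=O)c2ccc(OCC=C(C)C)cc2)c(F)c1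
A6 | alternative 2 | 5-fluoro-3,7-dimethoxy-2-[4-(3-methylbut-2-enyloxy)phenyl]-4H-chromen-4-one | COc1cc(F)c2c(=O)c(OC)c(-c3ccc(OCC=C(C)C)cc3)oc2c1
A7 | alternative 3 | 3-(tert-butyldimethylsilyloxy)-5-methoxy-2-[2-methoxy-2-(triphenylphosphoranylidene)acetyl]phenyl 4-(3-methylbut-2-enyloxy)benzoate | COC(=P(c1ccccc1)(c1ccccc1)c1ccccc1)C(=O)c1c(O[Si](C)(C)C(C)(C)C)cc(OC)cc1OC(=O)c1ccc(OCC=C(C)C)cc1
A8 | alternative 3 | 5-(tert-butyldimethylsilyloxy)-3,7-dimethoxy-2-[4-(3-methylbut-2-enyloxy)phenyl]-4H-chromen-4-one | COc1cc(O[Si](C)(C)C(C)(C)C)c2c(=O)c(OC)c(-c3ccc(OCC=C(C)C)cc3)oc2c1
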